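You asked for a quick number, so here is the problem as we have it.

| flask | starting material | partner | remark | time |
|---|---|---|---|---|
| zeta | 1.5 M | 0.35 equiv | run made earlier |  |
| beta | 1.5 M | 0.52 equiv | run made earlier |  |
| delta | 0.75 M | 0.70 equiv | run made earlier |  |
| flask | 1.5 M | 0.700 equiv |  | 30 min |

- zeta (time / min: product / %, open intermediate / %): 8.00: 23, 25; 15.0: 29, 24; 25.0: 33, 23; 30.0: 35, 21
- beta (time / min: product / %, open intermediate / %): 4.00: 23, 24; 10.0: 37, 21; 20.0: 47, 18; 30.0: 50, 16
- delta (time / min: product / %, open intermediate / %): 2.50: 9, 26; 6.00: 24, 24; 12.0: 40, 19; 30.0: 54, 16

(readings scatter by 1.5 percentage points)

- for product the crystals are counted in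
- as a solid, counted per litre of solution: crystals
- steps that have been proposed: starting material <-> open intermediate; partner -> second intermediate; open intermediate + second intermediate -> product; crystals <-> product; partner <-> dormant form
- the reaction counts as stopped when no species that holds the starting material changes by six tenths of a point or more over the second half of the time

1. at 30 min, what has stopped the reaction, if anything has (forward and back rates have come level / all of the starting material has reacted / it is still moving)
2. product at 30 min, in percent of the starting material charged
3. open intermediate at 30 min, in percent of the starting material charged

- We have no constants for this flask yet, but the runs offer a reading in place of one: the open share, c(open intermediate) over c(open intermediate) plus c(starting material), where that sum is the charge less product. Pooling the last readings of the three runs gives 0.329.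
- The symmetric case is our zero: two forms standing level would give 0.5, so this reading leaves starting material holding more than open intermediate.
- Your forecast is 63% product, 12% open intermediate and "it is still moving", on the ground that “partner limits the yield”.
- We accept that product for the flask. Our open share then gives 12.2% open intermediate in the flask, but the forecast reckons by the same kind of rule, so the match is no separate check.

The flask gives 65.2% product, 11.7% open intermediate and "it is still moving".

    starting material ⇌ open intermediate (K = 0.510, k = 0.0150 s⁻¹)
    partner → second intermediate (k = 0.0480 s⁻¹)
    open intermediate + second intermediate → product (k = 0.00630 M⁻¹ s⁻¹)
    crystals ⇌ product, rate k4*(cs4 - [product]) while solid is left; crystals form when [product] > cs4 (solubility = 0.540 M, k = 0.620 s⁻¹)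
    partner ⇌ dormant form (K = 0.770, k = 0.0220 s⁻¹)

- Our open share applied to the flask's product gives 11.4% open intermediate, against the 11.7% found, with 29.2% crystals counted in product; in this flask crystallising makes no difference to open intermediate. The neighbouring flask, charged with 0.280 equiv of partner, has 0% partner and 47.9% starting material left at 30.0 min, which makes partner the limiting reagent there, with 27.6% product and 0% crystals. The open share turns that product into 23.8% open intermediate, and the neighbouring flask holds 24.4%.

The runs come from a simulation for an exercise; the scatter is artificial.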